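**Strategy.** The route rests on cutting the dihydrofuran at O1–C7a and C3–C3a. Ring B is a hydroquinone whose fused carbons C3a/C7a lie between the para oxygens at C4 and C7, so it maps onto a symmetric 3,6-dioxygenated benzyne, while O1–C2–C3 is the C–O–C unit of a resveratrol epoxide. In one operation the aryne inserts into the benzylic C–O bond of enantiopure (2R,3R)-resveratrol oxide tripivalate, forming both bonds, the five-membered ring and the C3 centre, with C2 carried over intact. The precursors are a 2-silylaryl triflate with MOM ethers and the Shi epoxide; the 6-methylchromone is attached afterwards at C5 by Negishi coupling.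

Key step: step 8

Remark on the structures: the target is the trans (2S,3S) isomer and the (2R,3R)-oxirane is the matching enantiomer. C2 keeps its four bonds; only its CIP descriptor changes (R to S) when the neighbouring carbon exchanges oxygen for carbon. No structure needed correction.

Remark on the design: the oxirane is kept as the tripivalate, because the esters make it isolable while the para oxygen still supports the C3 cation. The chromone half is built from 2-methylresorcinol through a mirror-symmetric phenol, because acylation of C-methylphloroglucinol would leave two different ortho hydroxyls and could close to the 8-methyl isomer.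

**Aryne precursor**

Step 1
Reactants: 1 2,5-dihydroxybenzaldehyde
Product: 2 2,5-bis(methoxymethoxy)benzaldehyde
Conditions: MOMCl, i-Pr2NEt, CH2Cl2, 0 °C → rt
Reagents that add atoms: chloromethyl methyl ether (MOMCl), COCCl
Why: O-alkylation of both phenols (MOM protection) leaves the aldehyde free to become the third ring oxygen in the next step.

Step 2
Reactants: 2 2,5-bis(methoxymethoxy)benzaldehyde
Product: 4 2,5-bis(methoxymethoxy)phenol, via aryl formate 3 (not isolated)
Conditions: mCPBA, CH2Cl2, 0 °C → rt; aq NaHCO3 wash; then K2CO3 (cat.), MeOH, rt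
Reagents that add atoms: meta-chloroperbenzoic acid (mCPBA), OOC(=O)c1cccc(Cl)c1
Why: Baeyer–Villiger (Dakin-type) oxidation, in which the electron-rich aryl group migrates to oxygen to give formate 3, and mild methanolysis then frees the phenol without touching the MOM acetals.

Step 3
Reactants: 4 2,5-bis(methoxymethoxy)phenol
Product: 5 2,5-bis(methoxymethoxy)phenyl N-isopropylcarbamate
Conditions: i-PrNCO, Et3N (cat.), CH2Cl2, rt
Reagents that add atoms: isopropyl isocyanate, CC(C)N=C=O
Why: Base-catalysed addition of the phenol to the isocyanate installs a carbamate that directs ortho-metalation and can later be removed under mild E1cB conditions.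

Step 4
Reactants: 5 2,5-bis(methoxymethoxy)phenyl N-isopropylcarbamate
Product: 9 3,6-bis(methoxymethoxy)-2-(trimethylsilyl)phenyl N-isopropylcarbamate, via N-silyl carbamate 6 (not isolated), via aryllithium 7 (not isolated), via bis-silyl carbamate 8 (not isolated)
Conditions: TMSOTf, TMEDA, Et2O, 0 °C → rt; n-BuLi, TMEDA, −78 °C; TMSCl, −78 °C → rt; aq NH4Cl
Reagents that add atoms: chlorotrimethylsilane, C[Si](C)(C)Cl (the C–SiMe3 group); trimethylsilyl triflate, C[Si](C)(C)OS(=O)(=O)C(F)(F)F (N–SiMe3 of 6 to 8 only)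
Why: Carbamate-directed ortho-metalation, in which N-silylation masks the N–H, n-BuLi/TMEDA removes the only proton ortho to the carbamate (also ortho to a MOM ether, so both groups direct to it), TMSCl traps the aryllithium, and the N–Si bond is hydrolysed on work-up.

Step 5
Reactants: 9 3,6-bis(methoxymethoxy)-2-(trimethylsilyl)phenyl N-isopropylcarbamate
Product: 11 3,6-bis(methoxymethoxy)-2-(trimethylsilyl)phenyl trifluoromethanesulfonate, via silylphenol 10 (not isolated)
Conditions: DBU, Et2NH, MeCN, 40 °C; then PhNTf2, rt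
Reagents that add atoms: N-phenylbis(trifluoromethanesulfonimide), O=S(=O)(N(c1ccccc1)S(=O)(=O)C(F)(F)F)C(F)(F)F
Why: E1cB cleavage of the N-monoalkyl carbamate (the isocyanate is scavenged by Et2NH) frees the phenoxide, which is triflated in the same pot under conditions that leave the C–Si bond and the MOM ethers intact.

**Epoxide**

Step 6
Reactants: 12 resveratrol
Product: 13 resveratrol tripivalate, (E)-3,5,4'-tris(pivaloyloxy)stilbene
Conditions: PivCl, Et3N, DMAP (cat.), CH2Cl2, 0 °C → rt
Reagents that add atoms: pivaloyl chloride, CC(C)(C)C(Cl)=O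
Why: DMAP-catalysed acylation of all three phenols lowers the electron density of the stilbene, so that the alkene survives the oxidant and the derived oxirane does not ionise on its own.

Step 7
Reactants: 13 resveratrol tripivalate
Product: 14 (2R,3R)-2-[3,5-bis(pivaloyloxy)phenyl]-3-[4-(pivaloyloxy)phenyl]oxirane
Conditions: D-fructose-derived Shi ketone (30 mol %), Oxone, K2CO3, Bu4NHSO4, MeCN/DMM–aq borate/EDTA buffer, 0 °C
Reagents that add atoms: Oxone (potassium peroxymonosulfate), [K+].OOS(=O)(=O)[O-]
Why: Shi asymmetric epoxidation, in which the chiral dioxirane transfers oxygen to the trans alkene through a spiro transition state that for trans-stilbenes should give the (R,R)-oxirane and so sets both oxirane centres, while the hindered pivalates should survive the cold carbonate buffer.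

**Key step and bromination**

Step 8
Reactants: 11 3,6-bis(methoxymethoxy)-2-(trimethylsilyl)phenyl trifluoromethanesulfonate; 14 (2R,3R)-2-[3,5-bis(pivaloyloxy)phenyl]-3-[4-(pivaloyloxy)phenyl]oxirane
Product: 16 (2S,3S)-2-[3,5-bis(pivaloyloxy)phenyl]-4,7-bis(methoxymethoxy)-3-[4-(pivaloyloxy)phenyl]-2,3-dihydro-1-benzofuran, via benzyne 15 (not isolated)
Conditions: CsF (3 equiv), MeCN, rt; 11 (1.5 equiv) added slowly to 14
Reagents that add atoms: none
Why: Fluoride removes the silyl group of 11 and triflate departs to give the symmetric benzyne 15, whose strained triple bond is attacked by the oxirane oxygen of 14 to give an ortho-aryl anion/oxonium zwitterion. The oxonium C–O bond to the carbon that carries the 4-pivaloyloxyphenyl ring ionises and the aryl anion captures this carbon, so the aryne is formally inserted into the C–O σ-bond; the closest known reaction is the insertion of arynes into the benzylic C–O bond of aryl epoxides such as styrene oxide to give 3-aryl-2,3-dihydrobenzofurans. The dihydrofuran ring closes by C3–C3a bond formation, a three-to-five ring expansion that proceeds as an intramolecular collapse of the benzylic cation onto the aryl anion held next to it by O1 (SN1-like, not a constrained SN2 closure). C2 keeps all its bonds, and C3 is set under substrate control by C2: the cation is captured from the side on which O1 sits, with its aryl group turned away from the C2 aryl group, which should give the trans ring. The step needs ionisation at the right carbon, and this is secured by lone-pair donation from the para ester oxygen on one ring against two electron-withdrawing meta esters on the other; the orientation of the aryne is of no concern because both aryne carbons are equivalent. The hindered, weakly basic pivalates should not compete with the oxirane oxygen for the aryne and are stable to fluoride.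

Step 9
Reactants: 16 (2S,3S)-2-[3,5-bis(pivaloyloxy)phenyl]-4,7-bis(methoxymethoxy)-3-[4-(pivaloyloxy)phenyl]-2,3-dihydro-1-benzofuran
Product: 17 (2S,3S)-5-bromo-2-[3,5-bis(pivaloyloxy)phenyl]-4,7-bis(methoxymethoxy)-3-[4-(pivaloyloxy)phenyl]-2,3-dihydro-1-benzofuran
Conditions: NBS (1.0 equiv), MeCN, 0 °C, dark
Reagents that add atoms: N-bromosuccinimide, O=C1CCC(=O)N1Br
Why: Electrophilic aromatic bromination should go to ring B, the only ring not deactivated by esters, and within it to C5, which is para to O1 and ortho to the C4 MOM ether (the 5-position selectivity of 1,2,4-trialkoxybenzenes), not to C6.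

**Chromone half**

Step 10
Reactants: 18 2-methylresorcinol (2-methylbenzene-1,3-diol)
Product: 19 1,3-bis(methoxymethoxy)-2-methylbenzene
Conditions: MOMCl, i-Pr2NEt, CH2Cl2, 0 °C → rt
Reagents that add atoms: chloromethyl methyl ether (MOMCl), COCCl
Why: O-alkylation of both phenols gives a mirror-symmetric arene whose two MOM ethers become the acid-labile C5 and C7 oxygens of the chromone.

Step 11
Reactants: 19 1,3-bis(methoxymethoxy)-2-methylbenzene
Product: 21 3,5-bis(methoxymethoxy)-4-methylphenol, via aryl boronate 20 (not isolated)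
Conditions: [Ir(OMe)(cod)]2 (cat.), dtbpy (cat.), B2pin2, THF, 80 °C; then NaOH, H2O2, H2O, 0 °C → rt
Reagents that add atoms: hydrogen peroxide, OO (oxygen of the new OH); bis(pinacolato)diboron, CC1(C)OB(OC1(C)C)B1OC(C)(C)C(C)(C)O1 (Bpin of 20 only)
Why: Iridium-catalysed C–H borylation (Hartwig–Miyaura) is governed by sterics and takes the only ring C–H without an ortho substituent, para to the methyl group, and basic peroxide oxidises the boronate to the phenol at the same carbon.

Step 12
Reactants: 21 3,5-bis(methoxymethoxy)-4-methylphenol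
Product: 22 2-bromo-3,5-bis(methoxymethoxy)-4-methylphenol
Conditions: NBS (1.0 equiv), CH2Cl2, −78 → −20 °C
Reagents that add atoms: N-bromosuccinimide, O=C1CCC(=O)N1Br
Why: Electrophilic aromatic bromination ortho to the free phenol, where the two open ring positions are equivalent by symmetry, so that only over-bromination has to be held back by stoichiometry and low temperature.

Step 13
Reactants: 22 2-bromo-3,5-bis(methoxymethoxy)-4-methylphenol
Product: 24 1-[6-hydroxy-2,4-bis(methoxymethoxy)-3-methylphenyl]-2-methoxyethan-1-one, via dilithio phenoxide 23 (not isolated)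
Conditions: n-BuLi (2.2 equiv), THF, −78 °C; MeOCH2C(O)N(OMe)Me, −78 → 0 °C; aq NH4Cl
Reagents that add atoms: N-methoxy-N-methyl-2-methoxyacetamide (Weinreb amide), COCC(=O)N(C)OC
Why: Deprotonation of the phenol and bromine–lithium exchange give a dianion whose aryl carbon adds once to the Weinreb amide (stable chelated tetrahedral intermediate), so the ketone forms next to the one free hydroxyl, which is para to the methyl group.

Step 14
Reactants: 24 1-[6-hydroxy-2,4-bis(methoxymethoxy)-3-methylphenyl]-2-methoxyethan-1-one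
Product: 26 3-methoxy-5,7-bis(methoxymethoxy)-6-methyl-4H-chromen-4-one, via enaminone 25 (not isolated)
Conditions: DMF-DMA, toluene, 100 °C; then AcOH, 50 °C
Reagents that add atoms: N,N-dimethylformamide dimethyl acetal, COC(OC)N(C)C
Why: Enaminone chromone synthesis, in which condensation at the methoxy-bearing methylene gives 25 and the only free phenol then adds to the enamine carbon with loss of dimethylamine, so that the ring oxygen can only end up para to the methyl group (6-methyl isomer).

**Coupling and deprotection**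

Step 15
Reactants: 17 (2S,3S)-5-bromo-2-[3,5-bis(pivaloyloxy)phenyl]-4,7-bis(methoxymethoxy)-3-[4-(pivaloyloxy)phenyl]-2,3-dihydro-1-benzofuran; 26 3-methoxy-5,7-bis(methoxymethoxy)-6-methyl-4H-chromen-4-one
Product: 28 2-[(2S,3S)-2-[3,5-bis(pivaloyloxy)phenyl]-4,7-bis(methoxymethoxy)-3-[4-(pivaloyloxy)phenyl]-2,3-dihydro-1-benzofuran-5-yl]-3-methoxy-5,7-bis(methoxymethoxy)-6-methyl-4H-chromen-4-one, via chromonylzinc chloride 27 (not isolated)
Conditions: 26 (1.3 equiv), TMPZnCl·LiCl, THF, 25 °C; then 17, Pd(OAc)2 (5 mol %), SPhos (10 mol %), THF, 55 °C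
Reagents that add atoms: none
Why: Directed zincation followed by Negishi cross-coupling, in which the TMP-zinc base removes the only pyranone proton (C2–H, flanked by the ring oxygen and the 3-methoxy group) to give a zinc reagent that does not ring-open and tolerates the pivalates, and Pd/SPhos joins it to the electron-rich, ortho-substituted bromide at C5.

Step 16
Reactants: 28 2-[(2S,3S)-2-[3,5-bis(pivaloyloxy)phenyl]-4,7-bis(methoxymethoxy)-3-[4-(pivaloyloxy)phenyl]-2,3-dihydro-1-benzofuran-5-yl]-3-methoxy-5,7-bis(methoxymethoxy)-6-methyl-4H-chromen-4-one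
Product: 30 2-[(2S,3S)-2-(3,5-dihydroxyphenyl)-4,7-dihydroxy-3-(4-hydroxyphenyl)-2,3-dihydro-1-benzofuran-5-yl]-5,7-dihydroxy-3-methoxy-6-methyl-4H-chromen-4-one (target CNP0218412.2), via tetra-MOM triphenol 29 (not isolated)
Conditions: K2CO3, MeOH/THF, rt, Ar; then HCl (3 M in MeOH), 45 °C
Reagents that add atoms: none
Why: Base-catalysed transesterification removes the three aryl pivalates while the hydroquinone is still masked, and acid-catalysed acetal exchange with methanol then removes all four MOM ethers; C3 carries no leaving group and C2 carries an aryl ring with only meta oxygens that cannot support benzylic ionisation, so the (2S,3S) configuration should be kept.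

**Compound list**

1 | 2,5-dihydroxybenzaldehyde | O=Cc1cc(O)ccc1O | starting material
2 | 2,5-bis(methoxymethoxy)benzaldehyde | COCOc1ccc(OCOC)c(C=O)c1 | intermediate
3 | 2,5-bis(methoxymethoxy)phenyl formate | COCOc1ccc(OCOC)c(OC=O)c1 | intermediate
4 | 2,5-bis(methoxymethoxy)phenol | COCOc1ccc(OCOC)c(O)c1 | intermediate
5 | 2,5-bis(methoxymethoxy)phenyl N-isopropylcarbamate | COCOc1ccc(OCOC)c(OC(=O)NC(C)C)c1 | intermediate
6 | 2,5-bis(methoxymethoxy)phenyl N-isopropyl-N-(trimethylsilyl)carbamate | COCOc1ccc(OCOC)c(OC(=O)N(C(C)C)[Si](C)(C)C)c1 | intermediate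
7 | [2-[N-isopropyl-N-(trimethylsilyl)carbamoyloxy]-3,6-bis(methoxymethoxy)phenyl]lithium | [Li]c1c(OCOC)ccc(OCOC)c1OC(=O)N(C(C)C)[Si](C)(C)C | intermediate
8 | 3,6-bis(methoxymethoxy)-2-(trimethylsilyl)phenyl N-isopropyl-N-(trimethylsilyl)carbamate | C[Si](C)(C)c1c(OCOC)ccc(OCOC)c1OC(=O)N(C(C)C)[Si](C)(C)C | intermediate
9 | 3,6-bis(methoxymethoxy)-2-(trimethylsilyl)phenyl N-isopropylcarbamate | C[Si](C)(C)c1c(OCOC)ccc(OCOC)c1OC(=O)NC(C)C | intermediate
10 | 3,6-bis(methoxymethoxy)-2-(trimethylsilyl)phenol | C[Si](C)(C)c1c(OCOC)ccc(OCOC)c1O | intermediate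
11 | 3,6-bis(methoxymethoxy)-2-(trimethylsilyl)phenyl trifluoromethanesulfonate | C[Si](C)(C)c1c(OCOC)ccc(OCOC)c1OS(=O)(=O)C(F)(F)F | intermediate
12 | resveratrol, (E)-3,5,4'-trihydroxystilbene | Oc1ccc(/C=C/c2cc(O)cc(O)c2)cc1 | starting material
13 | resveratrol tripivalate, (E)-3,5,4'-tris(pivaloyloxy)stilbene | CC(C)(C)C(=O)Oc1ccc(/C=C/c2cc(OC(=O)C(C)(C)C)cc(OC(=O)C(C)(C)C)c2)cc1 | intermediate
14 | (2R,3R)-2-[3,5-bis(pivaloyloxy)phenyl]-3-[4-(pivaloyloxy)phenyl]oxirane | CC(C)(C)C(=O)Oc1ccc(cc1)[C@@H]1[C@@H](c2cc(OC(=O)C(C)(C)C)cc(OC(=O)C(C)(C)C)c2)O1 | intermediate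
15 | 3,6-bis(methoxymethoxy)benzyne | COCOC1=CC=C(OCOC)C#C1 | intermediate
16 | (2S,3S)-2-[3,5-bis(pivaloyloxy)phenyl]-4,7-bis(methoxymethoxy)-3-[4-(pivaloyloxy)phenyl]-2,3-dihydro-1-benzofuran | c1cc(OCOC)c2c(c1OCOC)[C@H](c1ccc(OC(=O)C(C)(C)C)cc1)[C@@H](c1cc(OC(=O)C(C)(C)C)cc(OC(=O)C(C)(C)C)c1)O2 | intermediate
17 | (2S,3S)-5-bromo-2-[3,5-bis(pivaloyloxy)phenyl]-4,7-bis(methoxymethoxy)-3-[4-(pivaloyloxy)phenyl]-2,3-dihydro-1-benzofuran | Brc1cc(OCOC)c2c(c1OCOC)[C@H](c1ccc(OC(=O)C(C)(C)C)cc1)[C@@H](c1cc(OC(=O)C(C)(C)C)cc(OC(=O)C(C)(C)C)c1)O2 | intermediate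
18 | 2-methylresorcinol (2-methylbenzene-1,3-diol) | Cc1c(O)cccc1O | starting material
19 | 1,3-bis(methoxymethoxy)-2-methylbenzene | Cc1c(OCOC)cccc1OCOC | intermediate
20 | 2-[3,5-bis(methoxymethoxy)-4-methylphenyl]-4,4,5,5-tetramethyl-1,3,2-dioxaborolane | Cc1c(OCOC)cc(cc1OCOC)B1OC(C)(C)C(C)(C)O1 | intermediate
21 | 3,5-bis(methoxymethoxy)-4-methylphenol | Cc1c(OCOC)cc(O)cc1OCOC | intermediate
22 | 2-bromo-3,5-bis(methoxymethoxy)-4-methylphenol | Cc1c(OCOC)cc(O)c(Br)c1OCOC | intermediate
23 | lithium 2-lithio-3,5-bis(methoxymethoxy)-4-methylphenoxide | Cc1c(OCOC)cc(O[Li])c([Li])c1OCOC | intermediate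
24 | 1-[6-hydroxy-2,4-bis(methoxymethoxy)-3-methylphenyl]-2-methoxyethan-1-one | Cc1c(OCOC)cc(O)c(C(=O)COC)c1OCOC | intermediate
25 | (Z)-3-(dimethylamino)-1-[6-hydroxy-2,4-bis(methoxymethoxy)-3-methylphenyl]-2-methoxyprop-2-en-1-one | Cc1c(OCOC)cc(O)c(C(=O)/C(OC)=C/N(C)C)c1OCOC | intermediate
26 | 3-methoxy-5,7-bis(methoxymethoxy)-6-methyl-4H-chromen-4-one | COc1coc2cc(OCOC)c(C)c(OCOC)c2c1=O | intermediate
27 | [3-methoxy-5,7-bis(methoxymethoxy)-6-methyl-4-oxo-4H-chromen-2-yl]zinc chloride | COc1c([Zn]Cl)oc2cc(OCOC)c(C)c(OCOC)c2c1=O | intermediate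
28 | 2-[(2S,3S)-2-[3,5-bis(pivaloyloxy)phenyl]-4,7-bis(methoxymethoxy)-3-[4-(pivaloyloxy)phenyl]-2,3-dihydro-1-benzofuran-5-yl]-3-methoxy-5,7-bis(methoxymethoxy)-6-methyl-4H-chromen-4-one | COc1c(-c2cc(OCOC)c3c(c2OCOC)[C@H](c2ccc(OC(=O)C(C)(C)C)cc2)[C@@H](c2cc(OC(=O)C(C)(C)C)cc(OC(=O)C(C)(C)C)c2)O3)oc2cc(OCOC)c(C)c(OCOC)c2c1=O | intermediate
29 | 2-[(2S,3S)-2-(3,5-dihydroxyphenyl)-3-(4-hydroxyphenyl)-4,7-bis(methoxymethoxy)-2,3-dihydro-1-benzofuran-5-yl]-3-methoxy-5,7-bis(methoxymethoxy)-6-methyl-4H-chromen-4-one | COc1c(-c2cc(OCOC)c3c(c2OCOC)[C@H](c2ccc(O)cc2)[C@@H](c2cc(O)cc(O)c2)O3)oc2cc(OCOC)c(C)c(OCOC)c2c1=O | intermediate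
30 | 2-[(2S,3S)-2-(3,5-dihydroxyphenyl)-4,7-dihydroxy-3-(4-hydroxyphenyl)-2,3-dihydro-1-benzofuran-5-yl]-5,7-dihydroxy-3-methoxy-6-methyl-4H-chromen-4-one | COc1c(-c2cc(O)c3c(c2O)[C@H](c2ccc(O)cc2)[C@@H](c2cc(O)cc(O)c2)O3)oc2cc(O)c(C)c(O)c2c1=O | target

**Step count and risk**

Total step count: 16. Longest linear sequence: 9 steps (steps 1–5, 8, 9, 15 and 16, from 2,5-dihydroxybenzaldehyde).

The three steps most likely to fail:

Step 8 (aryne insertion). The aryl anion of the zwitterion may be protonated by the medium, the benzylic cation may undergo a 1,2-hydride shift (Meinwald-type rearrangement) before ring closure, or the closure may give poor trans selectivity. The fallback sets out from 14 and comes back at 16, forming the same two bonds in separate, known operations while C2 still keeps its C–O bond. Acid-catalysed methanolysis of 14 (PPTS, MeOH/CH2Cl2, 0 °C) should open the oxirane at the 4-pivaloyloxyphenyl carbon to give (1R)-1-[3,5-bis(pivaloyloxy)phenyl]-2-methoxy-2-[4-(pivaloyloxy)phenyl]ethan-1-ol F1, as a mixture at the methoxy carbon, which does not matter. Palladium-catalysed C–O coupling of this secondary alcohol (t-BuBrettPhos Pd G3, Cs2CO3, toluene, 80 °C) with 2-bromo-1,4-bis(methoxymethoxy)benzene F2 (from commercial bromohydroquinone and MOMCl) should give the aryl ether 2-[(1R)-1-[3,5-bis(pivaloyloxy)phenyl]-2-methoxy-2-[4-(pivaloyloxy)phenyl]ethoxy]-1,4-bis(methoxymethoxy)benzene F3. A catalytic Lewis acid (Bi(OTf)3 or BF3·OEt2, CH2Cl2, −78 → 0 °C) then ionises the benzylic methyl ether. Intramolecular Friedel–Crafts alkylation at the only free position ortho to the ether oxygen should close the trans ring and give 16.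

Step 15 (zincation and Negishi coupling). Oxidative addition into the electron-rich, ortho-substituted bromide and transmetalation of the hindered chromonylzinc may both be slow, so that protodezincation and homocoupling take over. The fallback sets out from 17 and 26 and comes back at 28 with the polarity reversed. Miyaura borylation of 17 (Pd(dppf)Cl2, B2pin2, KOAc, dioxane, 90 °C) should give the pinacol boronate 2-[(2S,3S)-2-[3,5-bis(pivaloyloxy)phenyl]-4,7-bis(methoxymethoxy)-3-[4-(pivaloyloxy)phenyl]-2,3-dihydro-1-benzofuran-5-yl]-4,4,5,5-tetramethyl-1,3,2-dioxaborolane F4. Metalation of 26 at C2 (TMPZnCl·LiCl, or LiTMP at −78 °C) and quenching with iodine should give 2-iodo-3-methoxy-5,7-bis(methoxymethoxy)-6-methyl-4H-chromen-4-one F5. Suzuki–Miyaura coupling of the two (Pd(OAc)2/SPhos, K3PO4, toluene/H2O, 80 °C) should give 28.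

Step 4 (directed silylation). The silyl triflate used to mask the N–H may attack the MOM acetals, or incomplete N-silylation may let the carbamate collapse on lithiation by loss of isocyanate or acyl migration. The fallback sets out from 4 and comes back at 11 without any carbamate. Silylation of 4 with hexamethyldisilazane (neat, 80 °C) should give [2,5-bis(methoxymethoxy)phenoxy]trimethylsilane F6. LDA or LiTMP (THF, −78 °C → rt) should lithiate the position between the silyloxy group and the MOM ether and trigger a 1,3 O→C silyl shift (retro-Brook rearrangement) to the lithium salt of 10, which is triflated in the same flask with PhNTf2 to give 11.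

**Further compounds**

F1 | step 8 | (1R)-1-[3,5-bis(pivaloyloxy)phenyl]-2-methoxy-2-[4-(pivaloyloxy)phenyl]ethan-1-ol | COC(c1ccc(OC(=O)C(C)(C)C)cc1)[C@H](O)c1cc(OC(=O)C(C)(C)C)cc(OC(=O)C(C)(C)C)c1
F2 | step 8 | 2-bromo-1,4-bis(methoxymethoxy)benzene | COCOc1ccc(OCOC)c(Br)c1
F3 | step 8 | 2-[(1R)-1-[3,5-bis(pivaloyloxy)phenyl]-2-methoxy-2-[4-(pivaloyloxy)phenyl]ethoxy]-1,4-bis(methoxymethoxy)benzene | COC(c1ccc(OC(=O)C(C)(C)C)cc1)[C@@H](c1cc(OC(=O)C(C)(C)C)cc(OC(=O)C(C)(C)C)c1)Oc1cc(OCOC)ccc1OCOC
F4 | step 15 | 2-[(2S,3S)-2-[3,5-bis(pivaloyloxy)phenyl]-4,7-bis(methoxymethoxy)-3-[4-(pivaloyloxy)phenyl]-2,3-dihydro-1-benzofuran-5-yl]-4,4,5,5-tetramethyl-1,3,2-dioxaborolane | CC1(C)OB(OC1(C)C)c1cc(OCOC)c2c(c1OCOC)[C@H](c1ccc(OC(=O)C(C)(C)C)cc1)[C@@H](c1cc(OC(=O)C(C)(C)C)cc(OC(=O)C(C)(C)C)c1)O2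
F5 | step 15 | 2-iodo-3-methoxy-5,7-bis(methoxymethoxy)-6-methyl-4H-chromen-4-one | COc1c(I)oc2cc(OCOC)c(C)c(OCOC)c2c1=O
F6 | step 4 | [2,5-bis(methoxymethoxy)phenoxy]trimethylsilane | COCOc1ccc(OCOC)c(O[Si](C)(C)C)c1
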